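**Plan**

- Retrosynthetic cuts, in order: the C(sp)–C(sp2) bond of the enyne; then C6–O1 and C6–OMe of the 1,2-dioxane; then the C3–OO bond; finally the two allylic C–C bonds around a C6 ketone masked as a methylidene group.
- Enabling feature: ring carbon C6 carries O1, OMe and two carbon substituents and lies 1,4 to the peroxy carbon C3, so the dioxane is the cyclic methyl peroxyketal of an (S)-4-hydroperoxy ketone.
- Forward: 3-chloro-2-(chloromethyl)prop-1-ene is alkylated twice to give the open chain; the (R)-carbinol becomes a masked (S)-hydroperoxide; ozonolysis unveils the ketone; the only ring closes in step 10; the enyne is joined last.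
- Stereochemistry: C3 from (R)-BINAP/Ru hydrogenation followed by SN2 inversion; C6 from thermodynamic (anomeric) control in the ring closure; the E alkene from syn hydrozirconation.

Key step: step 10

Remark: 2-methoxyprop-2-yl hydroperoxide is not assumed to be a catalogue chemical and is made in step 7; all peroxides are handled cold, dilute and behind a shield.

**Route**

Step 1
Reactants: 1 (4-bromobut-1-yn-1-yl)trimethylsilane; 2 3-chloro-2-(chloromethyl)prop-1-ene
Product: 4 [6-(chloromethyl)hept-6-en-1-yn-1-yl]trimethylsilane, via silylbutynylmagnesium bromide 3 (not isolated)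
Conditions: Mg, THF, rt to 40 °C; then added to 2 (3 equiv), CuI (5 mol%), THF, −20 → 0 °C
Reagents that add atoms: none
Why: Copper-catalysed Grignard allylic substitution; the homopropargylic organomagnesium displaces one chloride of the symmetrical linchpin, SN2 and SN2' attack give the same product, and the excess of 2 (recovered by distillation) keeps double alkylation down.

Step 2
Reactants: 4 [6-(chloromethyl)hept-6-en-1-yn-1-yl]trimethylsilane; 5 methyl acetoacetate
Product: 7 methyl 6-methylidene-3-oxo-11-(trimethylsilyl)undec-10-ynoate, via acetoacetate dianion 6 (not isolated)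
Conditions: 5, NaH, THF, 0 °C; n-BuLi, 0 °C; then 4, 0 °C → rt; cold 1 M HCl quench
Reagents that add atoms: none
Why: Acetoacetate dianion γ-alkylation; the more basic terminal carbon of the dienolate attacks the allylic chloride by SN2, so the chain grows at C4 of the keto ester and the 1,3-dicarbonyl unit is kept.

Step 3
Reactants: 7 methyl 6-methylidene-3-oxo-11-(trimethylsilyl)undec-10-ynoate
Product: 8 methyl (3R)-3-hydroxy-6-methylidene-11-(trimethylsilyl)undec-10-ynoate
Conditions: RuCl2[(R)-BINAP] (1 mol%), H2 (4 atm), MeOH, 50 °C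
Reagents that add atoms: none
Why: Noyori asymmetric hydrogenation; the keto ester chelates ruthenium and (R)-BINAP directs hydride to the face that gives the (3R)-carbinol, while the non-chelating 1,1-disubstituted alkene and the silylalkyne are expected to stay untouched at low pressure.

Step 4
Reactants: 8 methyl (3R)-3-hydroxy-6-methylidene-11-(trimethylsilyl)undec-10-ynoate
Product: 9 (3R)-6-methylidene-11-(trimethylsilyl)undec-10-yne-1,3-diol
Conditions: LiBH4, THF, 0 °C → rt
Reagents that add atoms: none
Why: Borohydride ester reduction, accelerated by the neighbouring hydroxyl, gives the 1,3-diol without touching alkene, alkynylsilane or the carbinol centre.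

Step 5
Reactants: 9 (3R)-6-methylidene-11-(trimethylsilyl)undec-10-yne-1,3-diol
Product: 10 (3R)-1-[(tert-butyldiphenylsilyl)oxy]-6-methylidene-11-(trimethylsilyl)undec-10-yn-3-ol
Conditions: TBDPSCl (1.05 equiv), imidazole, CH2Cl2, 0 °C
Reagents that add atoms: tert-butylchlorodiphenylsilane, CC(C)(C)[Si](Cl)(c1ccccc1)c1ccccc1
Why: Sterically controlled monosilylation; the bulky chlorosilane reacts at the primary hydroxyl far faster than at the secondary one.

Step 6
Reactants: 10 (3R)-1-[(tert-butyldiphenylsilyl)oxy]-6-methylidene-11-(trimethylsilyl)undec-10-yn-3-ol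
Product: 11 (3R)-1-[(tert-butyldiphenylsilyl)oxy]-6-methylidene-11-(trimethylsilyl)undec-10-yn-3-yl methanesulfonate
Conditions: MsCl, Et3N, CH2Cl2, 0 °C
Reagents that add atoms: methanesulfonyl chloride, CS(=O)(=O)Cl
Why: O-sulfonylation takes place at oxygen with retention and turns the (R)-carbinol into a leaving group ready for inversion.

Step 7
Reactants: 12 2,3-dimethylbut-2-ene
Product: 13 2-methoxyprop-2-yl hydroperoxide
Conditions: O3, MeOH/CH2Cl2, −78 °C; N2 purge; used as a cold solution
Reagents that add atoms: ozone, [O-][O+]=O; methanol, CO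
Why: Criegee ozonolysis in a participating solvent; the symmetrical alkene fragments to acetone and acetone O-oxide, which methanol traps as the hydroperoxy ketal.

Step 8
Reactants: 11 (3R)-1-[(tert-butyldiphenylsilyl)oxy]-6-methylidene-11-(trimethylsilyl)undec-10-yn-3-yl methanesulfonate; 13 2-methoxyprop-2-yl hydroperoxide
Product: 14 (3S)-1-[(tert-butyldiphenylsilyl)oxy]-3-[(2-methoxypropan-2-yl)peroxy]-6-methylidene-11-(trimethylsilyl)undec-10-yne
Conditions: 13 (3 equiv), KOtBu (2.5 equiv), 18-crown-6, THF, 0 °C; then 11, 0 °C → rt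
Reagents that add atoms: none
Why: SN2 alkylation of a hydroperoxide anion; the α-effect nucleophile, only weakly basic once excess 13 has consumed all KOtBu, displaces the mesylate with inversion, so the (3R)-sulfonate gives the (3S)-peroxide with the O–O unit still masked as an acyclic peroxyketal.

Step 9
Reactants: 14 (3S)-1-[(tert-butyldiphenylsilyl)oxy]-3-[(2-methoxypropan-2-yl)peroxy]-6-methylidene-11-(trimethylsilyl)undec-10-yne
Product: 15 (9S)-11-[(tert-butyldiphenylsilyl)oxy]-9-[(2-methoxypropan-2-yl)peroxy]-1-(trimethylsilyl)undec-1-yn-6-one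
Conditions: O3, pyridine (3 equiv), CH2Cl2, −78 °C, Sudan red 7B endpoint
Reagents that add atoms: ozone, [O-][O+]=O
Why: Criegee ozonolysis of the electron-rich 1,1-disubstituted alkene is much faster than attack on the silylalkyne or the arene rings, the dye marks the endpoint, and pyridine turns the carbonyl oxide directly into the ketone so that no phosphine or sulfide reductant and no acid meets the peroxyketal.

Step 10
Reactants: 15 (9S)-11-[(tert-butyldiphenylsilyl)oxy]-9-[(2-methoxypropan-2-yl)peroxy]-1-(trimethylsilyl)undec-1-yn-6-one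
Product: 18 tert-butyl(2-{(3S,6R)-6-methoxy-6-[5-(trimethylsilyl)pent-4-yn-1-yl]-1,2-dioxan-3-yl}ethoxy)diphenylsilane, via free hydroperoxy ketone 16 (not isolated), via cyclic peroxyhemiketal 17 (not isolated)
Conditions: TsOH·H2O (10 mol%), HC(OMe)3 (3 equiv), MeOH (0.02 M), 0 °C → rt
Reagents that add atoms: methanol, CO
Why: Acid-catalysed transketalisation with methanol removes the 2-methoxyprop-2-yl group as 2,2-dimethoxypropane and frees hydroperoxide 16, whose terminal oxygen adds to the protonated C6 ketone to give peroxyhemiketal 17; ionisation of 17 to a cyclic peroxycarbenium ion and capture by methanol then install the C6–OMe bond. The closest known reaction type is the acid-mediated cyclisation of 4-hydroperoxy ketones and their acyclic peroxyketals to 3-alkoxy-1,2-dioxanes. The 1,2-dioxane closes by 6-exo-trig attack of O1 on the C6 carbonyl carbon. The C3 centre is not touched, and the new C6 centre is set under thermodynamic control: ionisation and recapture are reversible, so the chair with the C3 arm and the C6 chain both equatorial and the methoxy group axial (anomeric stabilisation) should accumulate, and that chair is the (3S,6R) isomer. The step needs ring closure to win over intermolecular peroxyketalisation and over plain dimethyl ketal formation; the 1,4 spacing of C3 and C6 and the dilution favour closure, any dimethyl ketal re-ionises to the same cation, and HC(OMe)3 removes water so the hemiketal does not persist. The alkynylsilane and the TBDPS ether should tolerate catalytic TsOH in methanol on this time scale, and partial loss of the silyl ether would converge in the next step.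

Step 11
Reactants: 18 tert-butyl(2-{(3S,6R)-6-methoxy-6-[5-(trimethylsilyl)pent-4-yn-1-yl]-1,2-dioxan-3-yl}ethoxy)diphenylsilane
Product: 19 2-[(3S,6R)-6-methoxy-6-(pent-4-yn-1-yl)-1,2-dioxan-3-yl]ethan-1-ol
Conditions: Bu4NF (2.5 equiv), THF, 0 °C → rt
Reagents that add atoms: none
Why: Fluoride-induced desilylation cleaves both the Si–O bond of the silyl ether and the Si–C(sp) bond of the alkynylsilane, while the peroxyketal offers fluoride no reactive site and the short cold exposure limits base-induced Kornblum–DeLaMare cleavage at C3–H.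

Step 12
Reactants: 19 2-[(3S,6R)-6-methoxy-6-(pent-4-yn-1-yl)-1,2-dioxan-3-yl]ethan-1-ol
Product: 20 2-[(3S,6R)-6-methoxy-6-(pent-4-yn-1-yl)-1,2-dioxan-3-yl]acetic acid
Conditions: TEMPO (20 mol%), PhI(OAc)2 (2.2 equiv), MeCN/aq. NaH2PO4–Na2HPO4 buffer (pH 7), 0 °C → rt
Reagents that add atoms: water, O
Why: Oxoammonium (TEMPO) oxidation with PhI(OAc)2 as terminal oxidant takes the primary alcohol through the aldehyde hydrate to the acid under buffered, metal-free conditions that should leave the O–O bond, the peroxyketal and the terminal alkyne alone.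

Step 13
Reactants: 21 undec-1-yne
Product: 23 (1E)-1-iodoundec-1-ene, via alkenylzirconocene chloride 22 (not isolated)
Conditions: Cp2Zr(H)Cl, THF, rt; then I2, 0 °C
Reagents that add atoms: iodine, II
Why: Hydrozirconation–iodinolysis; syn, anti-Markovnikov addition of Zr–H to the terminal alkyne and cleavage of the C–Zr bond by iodine with retention should give only the (E)-iodoalkene.

Step 14
Reactants: 20 2-[(3S,6R)-6-methoxy-6-(pent-4-yn-1-yl)-1,2-dioxan-3-yl]acetic acid; 23 (1E)-1-iodoundec-1-ene
Product: 24 2-[(3S,6R)-6-[(6E)-hexadec-6-en-4-yn-1-yl]-6-methoxy-1,2-dioxan-3-yl]acetic acid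
Conditions: PdCl2(PPh3)2 (5 mol%), CuI (10 mol%), i-Pr2NH (5 equiv), THF, degassed, rt; dilute acid work-up
Reagents that add atoms: none
Why: Sonogashira coupling; the alkenyl iodide adds to zerovalent palladium (formed in situ from the divalent palladium precatalyst) at room temperature with retention of the E geometry, the copper acetylide of 20 (carried as its ammonium carboxylate) transmetalates, and reductive elimination gives the enyne under conditions mild enough for an unstrained cyclic dialkyl peroxyketal.

**Compound list**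

1 | (4-bromobut-1-yn-1-yl)trimethylsilane | C[Si](C)(C)C#CCCBr | starting material
2 | 3-chloro-2-(chloromethyl)prop-1-ene | ClCC(=C)CCl | starting material
3 | [4-(trimethylsilyl)but-3-yn-1-yl]magnesium bromide | C[Si](C)(C)C#CCC[Mg]Br | intermediate
4 | [6-(chloromethyl)hept-6-en-1-yn-1-yl]trimethylsilane | C[Si](C)(C)C#CCCCC(=C)CCl | intermediate
5 | methyl acetoacetate (methyl 3-oxobutanoate) | COC(=O)CC(C)=O | starting material
6 | methyl acetoacetate dianion, sodium lithium dienolate | COC([O-])=CC([O-])=C.[Na+].[Li+] | intermediate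
7 | methyl 6-methylidene-3-oxo-11-(trimethylsilyl)undec-10-ynoate | COC(=O)CC(=O)CCC(=C)CCCC#C[Si](C)(C)C | intermediate
8 | methyl (3R)-3-hydroxy-6-methylidene-11-(trimethylsilyl)undec-10-ynoate | COC(=O)C[C@H](O)CCC(=C)CCCC#C[Si](C)(C)C | intermediate
9 | (3R)-6-methylidene-11-(trimethylsilyl)undec-10-yne-1,3-diol | OCC[C@H](O)CCC(=C)CCCC#C[Si](C)(C)C | intermediate
10 | (3R)-1-[(tert-butyldiphenylsilyl)oxy]-6-methylidene-11-(trimethylsilyl)undec-10-yn-3-ol | CC(C)(C)[Si](c1ccccc1)(c1ccccc1)OCC[C@H](O)CCC(=C)CCCC#C[Si](C)(C)C | intermediate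
11 | (3R)-1-[(tert-butyldiphenylsilyl)oxy]-6-methylidene-11-(trimethylsilyl)undec-10-yn-3-yl methanesulfonate | CC(C)(C)[Si](c1ccccc1)(c1ccccc1)OCC[C@H](OS(C)(=O)=O)CCC(=C)CCCC#C[Si](C)(C)C | intermediate
12 | 2,3-dimethylbut-2-ene | CC(C)=C(C)C | starting material
13 | 2-methoxyprop-2-yl hydroperoxide | COC(C)(C)OO | intermediate
14 | (3S)-1-[(tert-butyldiphenylsilyl)oxy]-3-[(2-methoxypropan-2-yl)peroxy]-6-methylidene-11-(trimethylsilyl)undec-10-yne | CC(C)(C)[Si](c1ccccc1)(c1ccccc1)OCC[C@@H](OOC(C)(C)OC)CCC(=C)CCCC#C[Si](C)(C)C | intermediate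
15 | (9S)-11-[(tert-butyldiphenylsilyl)oxy]-9-[(2-methoxypropan-2-yl)peroxy]-1-(trimethylsilyl)undec-1-yn-6-one | CC(C)(C)[Si](c1ccccc1)(c1ccccc1)OCC[C@@H](OOC(C)(C)OC)CCC(=O)CCCC#C[Si](C)(C)C | intermediate
16 | (9S)-11-[(tert-butyldiphenylsilyl)oxy]-9-hydroperoxy-1-(trimethylsilyl)undec-1-yn-6-one | CC(C)(C)[Si](c1ccccc1)(c1ccccc1)OCC[C@@H](OO)CCC(=O)CCCC#C[Si](C)(C)C | intermediate
17 | (6S)-6-{2-[(tert-butyldiphenylsilyl)oxy]ethyl}-3-[5-(trimethylsilyl)pent-4-yn-1-yl]-1,2-dioxan-3-ol (both C3 epimers) | C[Si](C)(C)C#CCCCC1(O)CC[C@@H](CCO[Si](c2ccccc2)(c2ccccc2)C(C)(C)C)OO1 | intermediate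
18 | tert-butyl(2-{(3S,6R)-6-methoxy-6-[5-(trimethylsilyl)pent-4-yn-1-yl]-1,2-dioxan-3-yl}ethoxy)diphenylsilane | C[Si](C)(C)C#CCCC[C@]1(OC)CC[C@@H](CCO[Si](c2ccccc2)(c2ccccc2)C(C)(C)C)OO1 | intermediate
19 | 2-[(3S,6R)-6-methoxy-6-(pent-4-yn-1-yl)-1,2-dioxan-3-yl]ethan-1-ol | C#CCCC[C@]1(OC)CC[C@@H](CCO)OO1 | intermediate
20 | 2-[(3S,6R)-6-methoxy-6-(pent-4-yn-1-yl)-1,2-dioxan-3-yl]acetic acid | C#CCCC[C@]1(OC)CC[C@@H](CC(=O)O)OO1 | intermediate
21 | undec-1-yne | CCCCCCCCCC#C | starting material
22 | chloridobis(cyclopentadienyl)[(1E)-undec-1-en-1-yl]zirconium | CCCCCCCCC/C=C/[Zr+2]Cl.[cH-]1cccc1.[cH-]1cccc1 | intermediate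
23 | (1E)-1-iodoundec-1-ene | CCCCCCCCC/C=C/I | intermediate
24 | 2-[(3S,6R)-6-[(6E)-hexadec-6-en-4-yn-1-yl]-6-methoxy-1,2-dioxan-3-yl]acetic acid | CCCCCCCCC/C=C/C#CCCC[C@]1(OC)CC[C@@H](CC(=O)O)OO1 | target

**Step count**

Total: 14 steps. Longest linear sequence: 12 steps (steps 1–6, 8–12 and 14); steps 7 and 13 are side branches.

**Steps most likely to fail**

Step 8. E2 elimination of the secondary mesylate and base-mediated cleavage of the alkynyl C–Si bond may outrun substitution by the bulky peroxide anion. The fallback sets out from alcohol 10 and returns at 14. It replaces the isolable mesylate by a triflate made and used in situ. Alcohol 10 is treated at −78 °C with Tf2O and 2,6-lutidine in CH2Cl2 to give (3R)-1-[(tert-butyldiphenylsilyl)oxy]-6-methylidene-11-(trimethylsilyl)undec-10-yn-3-yl trifluoromethanesulfonate F1. F1 is not stored but is met cold by the preformed potassium salt of 13 (KOtBu, THF, −78 → −20 °C). The much better leaving group should let the inverting displacement run at a temperature where elimination and desilylation are slow, and the product is 14.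

Step 10. The unmasked secondary hydroperoxide may fragment under acid or form intermolecular peroxyketals before the ring closes, and the C6 anomers may equilibrate less cleanly than the chair analysis predicts. The fallback sets out from mesylate 11 and returns at 18, closing the ring through the other C–O bond under base. Mesylate 11 is ozonised in MeOH/CH2Cl2 at −78 °C to a dye endpoint, where methanol traps the ketone O-oxide as (3R)-1-[(tert-butyldiphenylsilyl)oxy]-6-hydroperoxy-6-methoxy-11-(trimethylsilyl)undec-10-yn-3-yl methanesulfonate F2 (both C6 epimers). KOtBu and 18-crown-6 in toluene then drive a 6-exo-tet displacement of the mesylate by the hydroperoxide oxygen with inversion at C3. This should give 18 together with its C6 epimer tert-butyl(2-{(3S,6S)-6-methoxy-6-[5-(trimethylsilyl)pent-4-yn-1-yl]-1,2-dioxan-3-yl}ethoxy)diphenylsilane F3. F3 is separated and equilibrated to 18 with catalytic TsOH in MeOH on the closed ring, where no free hydroperoxide is exposed.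

Step 14. Coupling of the ammonium carboxylate may be sluggish because the carboxylate ties up copper, so that alkyne homocoupling or reductive O–O cleavage by low-valent palladium, copper or phosphine takes over. The fallback sets out from alcohol 19 and returns at 24, reversing the order of the last two operations. Neutral alcohol 19 is coupled with 23 under PdCl2(PPh3)2/CuI/i-Pr2NH to give 2-[(3S,6R)-6-[(6E)-hexadec-6-en-4-yn-1-yl]-6-methoxy-1,2-dioxan-3-yl]ethan-1-ol F4. The TEMPO/PhI(OAc)2 oxidation is then carried out last, on F4, to reach 24.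

**Further compounds**

F1 | step 8 | (3R)-1-[(tert-butyldiphenylsilyl)oxy]-6-methylidene-11-(trimethylsilyl)undec-10-yn-3-yl trifluoromethanesulfonate | CC(C)(C)[Si](c1ccccc1)(c1ccccc1)OCC[C@H](OS(=O)(=O)C(F)(F)F)CCC(=C)CCCC#C[Si](C)(C)C
F2 | step 10 | (3R)-1-[(tert-butyldiphenylsilyl)oxy]-6-hydroperoxy-6-methoxy-11-(trimethylsilyl)undec-10-yn-3-yl methanesulfonate (both C6 epimers) | CC(C)(C)[Si](c1ccccc1)(c1ccccc1)OCC[C@H](OS(C)(=O)=O)CCC(OC)(OO)CCCC#C[Si](C)(C)C
F3 | step 10 | tert-butyl(2-{(3S,6S)-6-methoxy-6-[5-(trimethylsilyl)pent-4-yn-1-yl]-1,2-dioxan-3-yl}ethoxy)diphenylsilane | C[Si](C)(C)C#CCCC[C@@]1(OC)CC[C@@H](CCO[Si](c2ccccc2)(c2ccccc2)C(C)(C)C)OO1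
F4 | step 14 | 2-[(3S,6R)-6-[(6E)-hexadec-6-en-4-yn-1-yl]-6-methoxy-1,2-dioxan-3-yl]ethan-1-ol | CCCCCCCCC/C=C/C#CCCC[C@]1(OC)CC[C@@H](CCO)OO1
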